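**Retrosynthetic overview**
- Target 9 ⇐ 4'-O-benzyl ether 8 by hydrogenolysis; the benzyl group is the only protecting group in the route.
- 8 ⇐ o-hydroxyaryl β-diketone 5. The C3–OSO3 bond comes from the diketonate carbon attacking a peroxide oxygen of peroxodisulfate, and the O1–C2 bond from cyclodehydration. The pyranone (ring C) is the only ring formed and is formed last.
- 5 ⇐ acetophenone 1 (ring A, with 7-OMe and 5-OH already in place) plus O-benzylvanillic acid 2 (ring B), joined by enolate C-aroylation.

Assumption: the target has no stereocentre and is achiral, so no enantiocontrol is needed; sulfate esters are handled as sodium salts and written, like the target, as neutral hydrogen sulfates (released by H+ exchange).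

**Step 1**
Reactants: 1 1-(2,6-dihydroxy-4-methoxyphenyl)ethan-1-one (2',6'-dihydroxy-4'-methoxyacetophenone); 2 4-(benzyloxy)-3-methoxybenzoic acid (O-benzylvanillic acid)
Product: 5 1-[4-(benzyloxy)-3-methoxyphenyl]-3-(2,6-dihydroxy-4-methoxyphenyl)propane-1,3-dione, via acid chloride 3 (not isolated), via trilithium enolate 4 (not isolated)
Conditions: 2, (COCl)2 (1.2 equiv), cat. DMF, CH2Cl2, 0 °C → rt, evaporate; 1, LiHMDS (4.1 equiv), THF, −78 → −10 °C, 2 h; add 3 (1.0 equiv) in THF at −78 °C → rt, 4 h; 1 M HCl quench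
Reagents that add atoms: none
Why: The enolate carbon of trianion 4 is its only good nucleophile (the chelated ortho-acyl phenoxides are poor ones), so acid chloride 3 is C-aroylated in a one-pot Baker–Venkataraman-type Claisen acylation of a ketone polyanion, the fourth equivalent of base taking up the more acidic diketone; no stereocentre is formed.

**Step 2**
Reactants: 5 1-[4-(benzyloxy)-3-methoxyphenyl]-3-(2,6-dihydroxy-4-methoxyphenyl)propane-1,3-dione
Product: 8 4'-O-benzylrhamnazin 3-O-sulfate (2-[4-(benzyloxy)-3-methoxyphenyl]-5-hydroxy-7-methoxy-4-oxo-4H-chromen-3-yl hydrogen sulfate), via sulfatoxy diketone 6 (not isolated), via hemiketal 7 (not isolated)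
Conditions: Na2S2O8 (1.05 equiv), NaHCO3/Na2CO3 buffer (pH ≈ 10), EDTA (1 mol%), MeCN/H2O 1:1, N2, dark, 5 → 20 °C, 16 h; then AcOH to pH 4–5, 60 °C, 2 h; C18 desalting (Na salt)
Reagents that add atoms: sodium peroxodisulfate, [Na+].[Na+].[O-]S(=O)(=O)OOS(=O)(=O)[O-]
Why: Proposed new method: C-sulfatoxylation of a β-diketonate by peroxodisulfate followed by cyclodehydration. The stabilised carbanion of 5 (pKa about 9) attacks a peroxide oxygen of S2O8(2−) in an SN2-at-oxygen step that expels sulfate and forms the C3–OSO3− bond (6), without the dearomatisation penalty that slows attack by the chelated ring-A phenoxide; the α-substituted keto form 6 then closes through phenol addition to the aroyl carbonyl (hemiketal 7) and loses water in the mild acetate buffer, which forms the O1–C2 bond and the aromatic pyranone while the sulfate monoester anion should survive these conditions; the closest known reaction types are the Elbs persulfate oxidation of phenolates, the α-benzoyloxylation of β-dicarbonyl enolates by dibenzoyl peroxide and the cyclodehydration that ends a Baker–Venkataraman flavone synthesis, and the transient stereocentres of 6 and 7 vanish on aromatisation.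

**Step 3**
Reactants: 8 4'-O-benzylrhamnazin 3-O-sulfate
Product: 9 rhamnazin 3-O-sulfate (5-hydroxy-2-(4-hydroxy-3-methoxyphenyl)-7-methoxy-4-oxo-4H-chromen-3-yl hydrogen sulfate)
Conditions: H2 (1 atm), 10% Pd/C, MeOH/H2O 9:1 (on the Na salt), rt, 2 h; filter; Dowex 50W-X8 (H+), 0 °C; lyophilise
Reagents that add atoms: none
Why: Catalytic hydrogenolysis of an aryl benzyl ether under neutral conditions, to which sulfate monoester salts and the tetrasubstituted, conjugated flavonol C2=C3 bond are inert; no stereocentre is involved.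

**Compound list**
1 | 1-(2,6-dihydroxy-4-methoxyphenyl)ethan-1-one | CC(=O)c1c(O)cc(OC)cc1O | starting material
2 | 4-(benzyloxy)-3-methoxybenzoic acid | COc1cc(C(=O)O)ccc1OCc1ccccc1 | starting material
3 | 4-(benzyloxy)-3-methoxybenzoyl chloride | COc1cc(C(=O)Cl)ccc1OCc1ccccc1 | intermediate
4 | trilithium enolate bis(phenoxide) of 1 | [Li+].[Li+].[Li+].C=C([O-])c1c([O-])cc(OC)cc1[O-] | intermediate
5 | 1-[4-(benzyloxy)-3-methoxyphenyl]-3-(2,6-dihydroxy-4-methoxyphenyl)propane-1,3-dione | COc1cc(O)c(C(=O)CC(=O)c2ccc(OCc3ccccc3)c(OC)c2)c(O)c1 | intermediate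
6 | 1-[4-(benzyloxy)-3-methoxyphenyl]-3-(2,6-dihydroxy-4-methoxyphenyl)-1,3-dioxopropan-2-yl hydrogen sulfate (racemic) | COc1cc(O)c(C(=O)C(OS(=O)(=O)O)C(=O)c2ccc(OCc3ccccc3)c(OC)c2)c(O)c1 | intermediate
7 | 2-[4-(benzyloxy)-3-methoxyphenyl]-2,5-dihydroxy-7-methoxy-4-oxochroman-3-yl hydrogen sulfate (racemic diastereomer mixture) | COc1cc(O)c2C(=O)C(OS(=O)(=O)O)C(O)(c3ccc(OCc4ccccc4)c(OC)c3)Oc2c1 | intermediate
8 | 4'-O-benzylrhamnazin 3-O-sulfate | COc1cc(O)c2c(=O)c(OS(=O)(=O)O)c(-c3ccc(OCc4ccccc4)c(OC)c3)oc2c1 | intermediate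
9 | rhamnazin 3-O-sulfate (achiral) | COc1cc(O)c2c(=O)c(OS(=O)(=O)O)c(-c3ccc(O)c(OC)c3)oc2c1 | target

**Total step count:** 3. **Longest linear sequence:** 3 steps (1 and 2 are both commercial and meet in step 1).

**Steps most likely to fail**

Step 2 (proposed new step). The risks are competing Elbs-type attack on the electron-rich ring A, retro-Claisen cleavage of 6, and loss of sulfate during dehydration. The fallback uses known chemistry, sets out from 5 and returns at 8. The diketonate of 5 is α-benzoyloxylated with dibenzoyl peroxide (aq. Na2CO3/CH2Cl2, Bu4NHSO4) to give 2-(4-(benzyloxy)-3-methoxybenzoyl)-2-benzoyloxy diketone, written here as 1-[4-(benzyloxy)-3-methoxyphenyl]-3-(2,6-dihydroxy-4-methoxyphenyl)-1,3-dioxopropan-2-yl benzoate F2. AcOH with cat. H2SO4 at 80 °C cyclodehydrates it to 3-O-benzoyl-4'-O-benzylrhamnazin F3. NaOH in aqueous EtOH removes the benzoate to give 4'-O-benzylrhamnazin F4. SO3·NMe3 with K2CO3 in DMF then sulfates the 3-OH, the only hydroxyl not locked in the 5-OH/C4=O chelate, and gives 8.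

Step 1. The risks are O-acylation or double acylation of the polyanion and incomplete enolisation of the hindered 2,6-dioxygenated ketone. The fallback sets out from 1 (with 3 made from 2 as before) and returns at 5 by the classical two-stage Baker–Venkataraman sequence. Mono-O-aroylation of 1 with 3 in pyridine at 0 °C gives 2-acetyl-3-hydroxy-5-methoxyphenyl 4-(benzyloxy)-3-methoxybenzoate F1. KOH in pyridine at 50 °C then moves the aroyl group from oxygen to the enolate carbon and gives 5.

Step 3. The risks are desulfation on the catalyst or during H+ exchange, and slow hydrogenolysis of the polar salt. The fallback sets out from 5 and returns at 9, removing the benzyl group before any sulfate is present. 5 is taken through F2 and F3 to 4'-O-benzylrhamnazin F4 as described above. Hydrogenolysis of F4 (H2, Pd/C, THF/MeOH) gives rhamnazin F5. Bu4NHSO4 with DCC in pyridine at 4 °C then sulfates the 3-OH in preference to the 4'-OH (the 5-OH is chelated), and cation exchange gives 9. The 3-OH-first selectivity is recalled from reported flavonol sulfations and should be checked on a small scale.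

**Further compounds**
F1 | step 1 | 2-acetyl-3-hydroxy-5-methoxyphenyl 4-(benzyloxy)-3-methoxybenzoate | CC(=O)c1c(O)cc(OC)cc1OC(=O)c1ccc(OCc2ccccc2)c(OC)c1
F2 | step 2 | 1-[4-(benzyloxy)-3-methoxyphenyl]-3-(2,6-dihydroxy-4-methoxyphenyl)-1,3-dioxopropan-2-yl benzoate (racemic) | COc1cc(O)c(C(=O)C(OC(=O)c2ccccc2)C(=O)c2ccc(OCc3ccccc3)c(OC)c2)c(O)c1
F3 | step 2 | 3-O-benzoyl-4'-O-benzylrhamnazin | COc1cc(O)c2c(=O)c(OC(=O)c3ccccc3)c(-c3ccc(OCc4ccccc4)c(OC)c3)oc2c1
F4 | step 2 | 4'-O-benzylrhamnazin | COc1cc(O)c2c(=O)c(O)c(-c3ccc(OCc4ccccc4)c(OC)c3)oc2c1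
F5 | step 3 | rhamnazin | COc1cc(O)c2c(=O)c(O)c(-c3ccc(O)c(OC)c3)oc2c1
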